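## Retrosynthetic overview

- The strategy rests on the trans-fused decalin (rings A and B, C1–C10, gem-dimethyl at C4, quaternary C10, C8=C9 with a methyl on C8 and C11 on C9). It is read as a folded geranyl chain joined to an acetoacetate, so that C8 arrives as a ketone and C9 carries an ester that becomes C11.
- Target ⇒ 3-furyl precursor (butenolide from the furan by singlet oxygen, then NaBH4) ⇒ Z-selective Wittig between a C1–C13 α-silyloxy ketone and a C14–C16 furyl ylide whose C16 carbinol comes from an asymmetric hydrogenation.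
- α-Silyloxy ketone ⇒ C11 allylic bromide + β-keto sulfone (C11–C12 bond, then desulfonylation); bromide ⇒ bicyclic keto ester (enol triflate methylation, ester reduction, bromination).
- Bicyclic keto ester ⇒ geranylated acetoacetate by enantioselective proton-initiated bicyclization, ring A closing first (C4–C5), ring B second (C9–C10) ⇒ methyl acetoacetate + geranyl bromide.

Key step: step 2

Notation: Dec = (4aS,8aS)-2,5,5,8a-tetramethyl-3,4,4a,5,6,7,8,8a-octahydronaphthalen-1-yl (C1–C10 with their four methyl groups, bonded through C9); TBS = tert-butyldimethylsilyl; atom numbers are labdane-type (decalin C1–C10, chain C11–C16, butenolide on C16).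

Assumption: methyl [(tert-butyldimethylsilyl)oxy]acetate and ethyl 3-(furan-3-yl)-3-oxopropanoate are taken as catalogue compounds.

## Route

Step 1
Reactants: 1 methyl acetoacetate; 2 geranyl bromide
Product: 4 methyl (6E)-7,11-dimethyl-3-oxododeca-6,10-dienoate, via acetoacetate dianion 3 (not isolated)
Conditions: NaH, THF, 0 °C; n-BuLi, 0 °C; then 2, 0 °C → rt; aq. HCl
Reagents that add atoms: none
Why: Weiler γ-alkylation, in which the more basic terminal carbanion of the acetoacetate dianion displaces the allylic bromide by SN2 without touching the (E)-alkene.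

Step 2
Reactants: 4 methyl (6E)-7,11-dimethyl-3-oxododeca-6,10-dienoate
Product: 5 methyl (1R,4aS,8aS)-5,5,8a-trimethyl-2-oxodecahydronaphthalene-1-carboxylate
Conditions: (R)-2-(2-fluorobenzyloxy)-2′-hydroxy-1,1′-binaphthyl (2.2 equiv), SnCl4 (2.0 equiv), toluene, −78 °C
Reagents that add atoms: none
Why: Proposed new method: the SnCl4-bound binaphthol is a chiral Lewis acid-assisted Brønsted acid that should protonate C3 of the terminal alkene of 4 from one face of a chair–chair folded chain, the C5=C10 alkene attacks the developing C4 cation (bond C4–C5) and the resulting C10 cation is captured by the enol carbon C9 of the β-keto ester (bond C9–C10), the enol proton returning to the ligand. The closest known reaction types are the SnCl4-promoted bicyclization of geranyl β-keto esters (racemic) and the binaphthol·SnCl4-induced enantioselective cyclization of geranyl aryl ethers and homogeranyl arenes; joining chiral proton initiation to a β-keto ester terminator is the part without direct precedent. Ring A closes in a 6-endo-trig chair closure of the C5=C10 alkene onto C4, and ring B in a 6-(enol-endo) chair closure by C-alkylation of the C8=C9 enol at C10. The trans relationship of C5 and C10 is controlled by the (E)-alkene and the chair–chair fold, their absolute configuration (5S,10S) by the face of protonation imposed by the (R)-ligand (the antipodal ligand would be taken if the sense proved opposite), and C9 by equilibration through the enol to the equatorial ester (9R). The step needs enantiofacial control over an achiral proton transfer from a substrate–SnCl4 chelate, which the excess of ligand over SnCl4 and the low temperature are meant to suppress; site selectivity for the terminal alkene, which follows from the internal alkene being the only nucleophile placed to form a six-membered ring; and C- over O-capture, which the soft enol carbon and the strain-free decalone favour.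

Step 3
Reactants: 5 methyl (1R,4aS,8aS)-5,5,8a-trimethyl-2-oxodecahydronaphthalene-1-carboxylate
Product: 7 methyl (4aS,8aS)-5,5,8a-trimethyl-2-(trifluoromethylsulfonyloxy)-3,4,4a,5,6,7,8,8a-octahydronaphthalene-1-carboxylate, via sodium enolate 6 (not isolated)
Conditions: NaH, Et2O, 0 °C → rt; Tf2O, −78 → 0 °C
Reagents that add atoms: trifluoromethanesulfonic anhydride, O=S(=O)(OS(=O)(=O)C(F)(F)F)C(F)(F)F
Why: The doubly activated C9–H is removed and the enolate oxygen on C8 is sulfonylated (enol triflate formation), which fixes the future alkene between C8 and C9 and erases the C9 stereocentre.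

Step 4
Reactants: 7 enol triflate
Product: 8 methyl (4aS,8aS)-2,5,5,8a-tetramethyl-3,4,4a,5,6,7,8,8a-octahydronaphthalene-1-carboxylate
Conditions: Fe(acac)3 (5 mol%), MeMgBr, THF/NMP, −30 → 0 °C
Reagents that add atoms: methylmagnesium bromide, C[Mg]Br
Why: Iron-catalysed Kumada-type cross-coupling of an alkenyl triflate derived from a β-keto ester is faster than Grignard addition to the hindered ester and places the C8 methyl on the pre-formed C8=C9 alkene without any elimination step.

Step 5
Reactants: 8 methyl Dec-carboxylate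
Product: 9 Dec-methanol [(5S,10S)-drim-8-en-11-ol]
Conditions: LiAlH4, Et2O, 0 °C → rt
Reagents that add atoms: none
Why: Hydride 1,2-reduction of the hindered α,β-unsaturated ester gives the primary allylic alcohol and leaves the tetrasubstituted alkene untouched.

Step 6
Reactants: 9 Dec-methanol
Product: 10 Dec-CH2Br [(5S,10S)-11-bromodrim-8-ene]
Conditions: PBr3, pyridine (cat.), Et2O, 0 °C; used crude
Reagents that add atoms: phosphorus tribromide, BrP(Br)Br
Why: Bromination of a primary allylic alcohol through its phosphite ester by SN2 at C11; transposition to the tertiary C8 position is disfavoured sterically and thermodynamically.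

Step 7
Reactants: 11 methyl phenyl sulfone; 12 methyl [(tert-butyldimethylsilyl)oxy]acetate
Product: 14 1-(TBS-oxy)-3-(phenylsulfonyl)propan-2-one, via lithiated sulfone 13 (not isolated)
Conditions: 11 (2.1 equiv), n-BuLi (2.1 equiv), THF, −78 → 0 °C; 12, −78 °C → rt; cold dilute HCl
Reagents that add atoms: none
Why: Claisen-type acylation of the α-sulfonyl carbanion by the ester; the β-keto sulfone is deprotonated by the second equivalent of carbanion as it forms, which prevents over-addition.

Step 8
Reactants: 10 Dec-CH2Br; 14 1-(TBS-oxy)-3-(phenylsulfonyl)propan-2-one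
Product: 15 1-(TBS-oxy)-3-(phenylsulfonyl)-4-Dec-butan-2-one (both C12 epimers)
Conditions: K2CO3, DMF, rt
Reagents that add atoms: none
Why: SN2 C-alkylation of the soft, doubly stabilised β-keto sulfone anion by the primary allylic bromide forms the C11–C12 bond; the new C12 stereocentre forms as a mixture and is removed in step 9.

Step 9
Reactants: 15 alkylated β-keto sulfone
Product: 16 1-(TBS-oxy)-4-Dec-butan-2-one
Conditions: Al foil, HgCl2 (2% aq.), THF/H2O 9:1, rt
Reagents that add atoms: none
Why: Reductive desulfonylation of a β-keto sulfone by aluminium amalgam (electron transfer, loss of benzenesulfinate, protonation of the enolate); because the sulfone sits α to a ketone and not on an allylic carbon, its removal cannot shift or scramble an alkene.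

Step 10
Reactants: 17 ethyl 3-(furan-3-yl)-3-oxopropanoate
Product: 18 ethyl (3R)-3-(furan-3-yl)-3-hydroxypropanoate
Conditions: [RuCl(p-cymene)((S)-BINAP)]Cl (1 mol%), H2 (50 atm), EtOH, 50 °C
Reagents that add atoms: none
Why: Noyori asymmetric hydrogenation of a β-keto ester through the ester-chelated ketone sets C16; by the standard model (R)-BINAP gives (R)-3-hydroxybutanoates and, with the same facial sense, (S)-carbinols when the ketone substituent outranks the CH2CO2Et arm, so (S)-BINAP is chosen for (R)-18.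

Step 11
Reactants: 18 ethyl (3R)-3-(furan-3-yl)-3-hydroxypropanoate
Product: 19 ethyl (3R)-3-(TBS-oxy)-3-(furan-3-yl)propanoate
Conditions: TBSCl, imidazole, DMF, rt
Reagents that add atoms: tert-butyldimethylsilyl chloride, CC(C)(C)[Si](C)(C)Cl
Why: Imidazole-promoted silylation of the secondary alcohol, which also blocks retro-aldol and dehydration pathways in the following steps.

Step 12
Reactants: 19 ethyl (3R)-3-(TBS-oxy)-3-(furan-3-yl)propanoate
Product: 20 (3R)-3-(TBS-oxy)-3-(furan-3-yl)propan-1-ol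
Conditions: DIBAL-H (iBu2AlH), CH2Cl2, −78 → 0 °C
Reagents that add atoms: none
Why: Hydride reduction of the ester to the primary alcohol at low temperature, under which the silyl ether and the furan are inert.

Step 13
Reactants: 20 (3R)-3-(TBS-oxy)-3-(furan-3-yl)propan-1-ol
Product: 21 tert-butyl{[(1R)-1-(furan-3-yl)-3-iodopropyl]oxy}dimethylsilane
Conditions: I2, PPh3, imidazole, CH2Cl2, 0 °C → rt
Reagents that add atoms: iodine, II
Why: Appel-type (Garegg–Samuelsson) iodination of the primary alcohol by SN2 on the alkoxyphosphonium ion, buffered by imidazole so that the acid-sensitive furylcarbinyl silyl ether survives.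

Step 14
Reactants: 21 tert-butyl{[(1R)-1-(furan-3-yl)-3-iodopropyl]oxy}dimethylsilane
Product: 22 [(3R)-3-(TBS-oxy)-3-(furan-3-yl)propyl]triphenylphosphonium iodide
Conditions: PPh3, iPr2NEt (cat.), MeCN, 80 °C
Reagents that add atoms: triphenylphosphine, c1ccc(cc1)P(c1ccccc1)c1ccccc1
Why: SN2 quaternisation of triphenylphosphine by the primary iodide; the γ-silyloxy group is too remote to eliminate.

Step 15
Reactants: 22 [(3R)-3-(TBS-oxy)-3-(furan-3-yl)propyl]triphenylphosphonium iodide; 16 1-(TBS-oxy)-4-Dec-butan-2-one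
Product: 24 3-[(1R,3Z)-1-(TBS-oxy)-4-(TBS-oxymethyl)-6-Dec-hex-3-en-1-yl]furan, via phosphonium ylide 23 (not isolated)
Conditions: 22, KHMDS, THF, −78 → 0 °C; then 16, THF, −78 °C → rt
Reagents that add atoms: none
Why: Wittig reaction of a non-stabilised ylide with an α-alkoxy ketone under salt-free conditions, a combination known (Still's trisubstituted allylic alcohol synthesis) to place the alkoxymethyl group cis to the ylide-derived carbon, which sets the (Z)-C13=C14 alkene with C12 trans to C15.

Step 16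
Reactants: 24 3-[(1R,3Z)-1-(TBS-oxy)-4-(TBS-oxymethyl)-6-Dec-hex-3-en-1-yl]furan
Product: 25 4-[(1R,3Z)-1-(TBS-oxy)-4-(TBS-oxymethyl)-6-Dec-hex-3-en-1-yl]-5-hydroxyfuran-2(5H)-one (hemiacetal epimers)
Conditions: O2, hν (visible), tetraphenylporphyrin (cat.), iPr2NEt, CH2Cl2, −78 °C
Reagents that add atoms: dioxygen, O=O
Why: Sensitised [4+2] addition of singlet oxygen to the furan gives the 2,5-endoperoxide, from which the hindered base removes the less shielded proton remote from the side chain (Faulkner's regioselective furan photooxygenation), so the carbonyl forms distal and the hemiacetal carbon next to the side chain; at −78 °C the furan should react faster than the tri- and tetrasubstituted alkenes, and the hemiacetal epimers converge in step 17.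

Step 17
Reactants: 25 γ-hydroxybutenolide
Product: 26 4-[(1R,3Z)-1-(TBS-oxy)-4-(TBS-oxymethyl)-6-Dec-hex-3-en-1-yl]furan-2(5H)-one
Conditions: NaBH4, EtOH, 0 °C; then 1 M HCl to pH 3, 0 °C
Reagents that add atoms: none
Why: Borohydride reduces the aldehyde of the ring-opened formyl-acrylate tautomer, and acidification relactonises the (Z)-4-hydroxy-enoate to the 4-substituted furan-2(5H)-one, with the CH2–O carbon next to the substituted ring carbon as in the target.

Step 18
Reactants: 26 bis-TBS butenolide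
Product: 27 4-[(1R,3Z)-1-hydroxy-4-(hydroxymethyl)-6-Dec-hex-3-en-1-yl]furan-2(5H)-one (CNP0224983.2)
Conditions: HF·pyridine, pyridine, THF, 0 °C → rt
Reagents that add atoms: none
Why: Fluoride cleavage of both silyl ethers under buffered, non-basic conditions, which avoids deprotonation at C16 or at the butenolide γ-carbon and so preserves the C16 configuration.

## Compound list

1 | methyl acetoacetate | COC(=O)CC(C)=O | starting material
2 | geranyl bromide, (2E)-1-bromo-3,7-dimethylocta-2,6-diene | BrC/C=C(\C)CCC=C(C)C | starting material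
3 | methyl acetoacetate dianion (sodium lithium salt) | [Li+].[Na+].COC(=O)[CH-]C(=O)[CH2-] | intermediate
4 | methyl (6E)-7,11-dimethyl-3-oxododeca-6,10-dienoate | COC(=O)CC(=O)CC/C=C(\C)CCC=C(C)C | intermediate
5 | methyl (1R,4aS,8aS)-5,5,8a-trimethyl-2-oxodecahydronaphthalene-1-carboxylate (trans-fused) | O=C1[C@H](C(=O)OC)[C@@]2(C)CCCC(C)(C)[C@@H]2CC1 | intermediate
6 | sodium enolate of 5 | [Na+].[O-]C1=C(C(=O)OC)[C@@]2(C)CCCC(C)(C)[C@@H]2CC1 | intermediate
7 | methyl (4aS,8aS)-5,5,8a-trimethyl-2-(trifluoromethylsulfonyloxy)-3,4,4a,5,6,7,8,8a-octahydronaphthalene-1-carboxylate | O=S(=O)(OC1=C(C(=O)OC)[C@@]2(C)CCCC(C)(C)[C@@H]2CC1)C(F)(F)F | intermediate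
8 | methyl (4aS,8aS)-2,5,5,8a-tetramethyl-3,4,4a,5,6,7,8,8a-octahydronaphthalene-1-carboxylate | CC1=C(C(=O)OC)[C@@]2(C)CCCC(C)(C)[C@@H]2CC1 | intermediate
9 | [(4aS,8aS)-2,5,5,8a-tetramethyl-3,4,4a,5,6,7,8,8a-octahydronaphthalen-1-yl]methanol | CC1=C(CO)[C@@]2(C)CCCC(C)(C)[C@@H]2CC1 | intermediate
10 | (4aS,8aS)-4-(bromomethyl)-3,4a,8,8-tetramethyl-1,2,4a,5,6,7,8,8a-octahydronaphthalene | CC1=C(CBr)[C@@]2(C)CCCC(C)(C)[C@@H]2CC1 | intermediate
11 | methyl phenyl sulfone | CS(=O)(=O)c1ccccc1 | starting material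
12 | methyl [(tert-butyldimethylsilyl)oxy]acetate | COC(=O)CO[Si](C)(C)C(C)(C)C | starting material
13 | (phenylsulfonyl)methyllithium | [Li+].[CH2-]S(=O)(=O)c1ccccc1 | intermediate
14 | 1-[(tert-butyldimethylsilyl)oxy]-3-(phenylsulfonyl)propan-2-one | CC(C)(C)[Si](C)(C)OCC(=O)CS(=O)(=O)c1ccccc1 | intermediate
15 | 1-[(tert-butyldimethylsilyl)oxy]-3-(phenylsulfonyl)-4-[(4aS,8aS)-2,5,5,8a-tetramethyl-3,4,4a,5,6,7,8,8a-octahydronaphthalen-1-yl]butan-2-one (both C3 epimers) | CC1=C(CC(C(=O)CO[Si](C)(C)C(C)(C)C)S(=O)(=O)c3ccccc3)[C@@]2(C)CCCC(C)(C)[C@@H]2CC1 | intermediate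
16 | 1-[(tert-butyldimethylsilyl)oxy]-4-[(4aS,8aS)-2,5,5,8a-tetramethyl-3,4,4a,5,6,7,8,8a-octahydronaphthalen-1-yl]butan-2-one | CC1=C(CCC(=O)CO[Si](C)(C)C(C)(C)C)[C@@]2(C)CCCC(C)(C)[C@@H]2CC1 | intermediate
17 | ethyl 3-(furan-3-yl)-3-oxopropanoate | CCOC(=O)CC(=O)c1ccoc1 | starting material
18 | ethyl (3R)-3-(furan-3-yl)-3-hydroxypropanoate | CCOC(=O)C[C@@H](O)c1ccoc1 | intermediate
19 | ethyl (3R)-3-[(tert-butyldimethylsilyl)oxy]-3-(furan-3-yl)propanoate | CCOC(=O)C[C@@H](O[Si](C)(C)C(C)(C)C)c1ccoc1 | intermediate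
20 | (3R)-3-[(tert-butyldimethylsilyl)oxy]-3-(furan-3-yl)propan-1-ol | OCC[C@@H](O[Si](C)(C)C(C)(C)C)c1ccoc1 | intermediate
21 | tert-butyl{[(1R)-1-(furan-3-yl)-3-iodopropyl]oxy}dimethylsilane | ICC[C@@H](O[Si](C)(C)C(C)(C)C)c1ccoc1 | intermediate
22 | {(3R)-3-[(tert-butyldimethylsilyl)oxy]-3-(furan-3-yl)propyl}triphenylphosphonium iodide | [I-].c1ccccc1[P+](c1ccccc1)(c1ccccc1)CC[C@@H](O[Si](C)(C)C(C)(C)C)c1ccoc1 | intermediate
23 | {(3R)-3-[(tert-butyldimethylsilyl)oxy]-3-(furan-3-yl)propylidene}triphenylphosphorane | c1ccccc1P(c1ccccc1)(c1ccccc1)=CC[C@@H](O[Si](C)(C)C(C)(C)C)c1ccoc1 | intermediate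
24 | 3-[(1R,3Z)-1-[(tert-butyldimethylsilyl)oxy]-4-{[(tert-butyldimethylsilyl)oxy]methyl}-6-[(4aS,8aS)-2,5,5,8a-tetramethyl-3,4,4a,5,6,7,8,8a-octahydronaphthalen-1-yl]hex-3-en-1-yl]furan | CC1=C(CC/C(=C/C[C@@H](O[Si](C)(C)C(C)(C)C)c3ccoc3)CO[Si](C)(C)C(C)(C)C)[C@@]2(C)CCCC(C)(C)[C@@H]2CC1 | intermediate
25 | 4-[(1R,3Z)-1-[(tert-butyldimethylsilyl)oxy]-4-{[(tert-butyldimethylsilyl)oxy]methyl}-6-[(4aS,8aS)-2,5,5,8a-tetramethyl-3,4,4a,5,6,7,8,8a-octahydronaphthalen-1-yl]hex-3-en-1-yl]-5-hydroxyfuran-2(5H)-one (C5 epimers) | CC1=C(CC/C(=C/C[C@@H](O[Si](C)(C)C(C)(C)C)C3=CC(=O)OC3O)CO[Si](C)(C)C(C)(C)C)[C@@]2(C)CCCC(C)(C)[C@@H]2CC1 | intermediate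
26 | 4-[(1R,3Z)-1-[(tert-butyldimethylsilyl)oxy]-4-{[(tert-butyldimethylsilyl)oxy]methyl}-6-[(4aS,8aS)-2,5,5,8a-tetramethyl-3,4,4a,5,6,7,8,8a-octahydronaphthalen-1-yl]hex-3-en-1-yl]furan-2(5H)-one | CC1=C(CC/C(=C/C[C@@H](O[Si](C)(C)C(C)(C)C)C3=CC(=O)OC3)CO[Si](C)(C)C(C)(C)C)[C@@]2(C)CCCC(C)(C)[C@@H]2CC1 | intermediate
27 | 4-[(1R,3Z)-1-hydroxy-4-(hydroxymethyl)-6-[(4aS,8aS)-2,5,5,8a-tetramethyl-3,4,4a,5,6,7,8,8a-octahydronaphthalen-1-yl]hex-3-en-1-yl]furan-2(5H)-one | CC1=C(CC/C(=C/C[C@@H](O)C2=CC(=O)OC2)CO)[C@@]2(C)CCCC(C)(C)[C@@H]2CC1 | target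

## Summary

Total step count: 18. Longest linear sequence: 12 steps (steps 1–6, 8, 9, 15–18).

### Steps most likely to fail

**1. Step 2 (proposed new method).** The substrate can chelate SnCl4 and act as its own achiral proton source, which would erode the enantiomeric excess. The cascade may also stop after ring A by proton loss, or the C10 cation may be captured at oxygen.

Fallback, from 4 back to 5: cyclise 4 with achiral SnCl4 (CH2Cl2, −78 °C → rt), the known racemic bicyclization of geranyl β-keto esters. This gives 5 mixed with its enantiomer, methyl (1S,4aR,8aR)-5,5,8a-trimethyl-2-oxodecahydronaphthalene-1-carboxylate F1. Condense the racemate with (R)-1-phenylethylamine (AcOH cat., toluene, Dean–Stark) to give the β-enamino ester of 5, methyl (4aS,8aS)-5,5,8a-trimethyl-2-{[(1R)-1-phenylethyl]amino}-3,4,4a,5,6,7,8,8a-octahydronaphthalene-1-carboxylate F2, and its (4aR,8aR) diastereomer F3. Separate them by crystallisation or chromatography, then hydrolyse F2 (aq. HCl, THF, rt) to return 5 as a single enantiomer, the ester settling equatorial again.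

**2. Step 15.** Geometric control may erode (the ylide-derived carbon ending trans to the silyloxymethyl group), and the basic ylide may enolise the ketone instead of adding.

Fallback, from 21 and 16 back to 24, by a stepwise Horner–Wittig sequence in which geometry comes from separation and stereospecific elimination. Alkylate sodium diphenylphosphinite (Ph2P(O)H, NaH, THF) with 21 to give {(3R)-3-[(tert-butyldimethylsilyl)oxy]-3-(furan-3-yl)propyl}diphenylphosphine oxide F4. Lithiate F4 (n-BuLi, THF, −78 °C), add 16 and quench cold to give the β-hydroxy phosphine oxides. Chromatography separates the (13S,14R) adduct F5 and the (13R,14S) adduct F6 from the (13S,14S) adduct F7 and the (13R,14R) adduct F8. Syn-elimination of F5 and F6 (NaH, DMF, rt) places the silyloxymethyl group cis to C15 and gives 24.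

**3. Step 16.** The singlet-oxygen ene reaction at the tetrasubstituted C8=C9 alkene (or at C13=C14) may compete with furan cycloaddition, and regiocontrol may be lost in the base-induced opening of the endoperoxide.

Fallback, from 24 back to 26, without singlet oxygen. Sterically controlled C–H borylation at the furan α-carbon remote from the side chain ([Ir(OMe)(cod)]2, 4,4′-di-tert-butyl-2,2′-bipyridine, B2pin2, hexane, rt → 50 °C) gives the 5-(pinacolboryl)furan F9. Oxidation of the C–B bond (NaBO3·4H2O, THF/H2O, 0 °C) gives the 2-hydroxyfuran, which tautomerises (brief Et3N if needed) to the conjugated butenolide 26. This bypasses 25 and step 17.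

Further compounds
F1 | step 2 | methyl (1S,4aR,8aR)-5,5,8a-trimethyl-2-oxodecahydronaphthalene-1-carboxylate | O=C1[C@@H](C(=O)OC)[C@]2(C)CCCC(C)(C)[C@H]2CC1
F2 | step 2 | methyl (4aS,8aS)-5,5,8a-trimethyl-2-{[(1R)-1-phenylethyl]amino}-3,4,4a,5,6,7,8,8a-octahydronaphthalene-1-carboxylate | C[C@@H](NC1=C(C(=O)OC)[C@@]2(C)CCCC(C)(C)[C@@H]2CC1)c3ccccc3
F3 | step 2 | methyl (4aR,8aR)-5,5,8a-trimethyl-2-{[(1R)-1-phenylethyl]amino}-3,4,4a,5,6,7,8,8a-octahydronaphthalene-1-carboxylate | C[C@@H](NC1=C(C(=O)OC)[C@]2(C)CCCC(C)(C)[C@H]2CC1)c3ccccc3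
F4 | step 15 | {(3R)-3-[(tert-butyldimethylsilyl)oxy]-3-(furan-3-yl)propyl}diphenylphosphine oxide | O=P(c1ccccc1)(c1ccccc1)CC[C@@H](O[Si](C)(C)C(C)(C)C)c1ccoc1
F5 | step 15 | (13S,14R)-β-hydroxy phosphine oxide adduct of F4 and 16 (C13 carbinol, C14 bearing Ph2P(O), C16 R) | CC1=C(CC[C@](O)(CO[Si](C)(C)C(C)(C)C)[C@H](P(=O)(c4ccccc4)c5ccccc5)C[C@@H](O[Si](C)(C)C(C)(C)C)c3ccoc3)[C@@]2(C)CCCC(C)(C)[C@@H]2CC1
F6 | step 15 | (13R,14S)-β-hydroxy phosphine oxide adduct of F4 and 16 | CC1=C(CC[C@@](O)(CO[Si](C)(C)C(C)(C)C)[C@@H](P(=O)(c4ccccc4)c5ccccc5)C[C@@H](O[Si](C)(C)C(C)(C)C)c3ccoc3)[C@@]2(C)CCCC(C)(C)[C@@H]2CC1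
F7 | step 15 | (13S,14S)-β-hydroxy phosphine oxide adduct of F4 and 16 | CC1=C(CC[C@](O)(CO[Si](C)(C)C(C)(C)C)[C@@H](P(=O)(c4ccccc4)c5ccccc5)C[C@@H](O[Si](C)(C)C(C)(C)C)c3ccoc3)[C@@]2(C)CCCC(C)(C)[C@@H]2CC1
F8 | step 15 | (13R,14R)-β-hydroxy phosphine oxide adduct of F4 and 16 | CC1=C(CC[C@@](O)(CO[Si](C)(C)C(C)(C)C)[C@H](P(=O)(c4ccccc4)c5ccccc5)C[C@@H](O[Si](C)(C)C(C)(C)C)c3ccoc3)[C@@]2(C)CCCC(C)(C)[C@@H]2CC1
F9 | step 16 | 2-{4-[(1R,3Z)-1-[(tert-butyldimethylsilyl)oxy]-4-{[(tert-butyldimethylsilyl)oxy]methyl}-6-[(4aS,8aS)-2,5,5,8a-tetramethyl-3,4,4a,5,6,7,8,8a-octahydronaphthalen-1-yl]hex-3-en-1-yl]furan-2-yl}-4,4,5,5-tetramethyl-1,3,2-dioxaborolane | CC1=C(CC/C(=C/C[C@@H](O[Si](C)(C)C(C)(C)C)c3cc(B4OC(C)(C)C(C)(C)O4)oc3)CO[Si](C)(C)C(C)(C)C)[C@@]2(C)CCCC(C)(C)[C@@H]2CC1
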